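**Plan** (oxolane numbering: O-1, C-2 aryl, C-3 CH2O-stearoyl, C-4 benzyl, C-5 H2)
Retrosynthesis: remove the stearate and both phenol benzyl ethers, read C-5 as a lactone carbonyl and the C-3 CH2O arm as the stump of a propenyl group, then cut the γ-lactone at C-3–C-4 and at O-1–C-5 together.
Enabling feature: C-3 bears a one-carbon arm and can be the terminus of an allylic ester; C-4–C-5 is the α-carbon and acyl carbon of a 3-arylpropanoate; the benzylic oxygen O-1 on C-2 lies γ to that acyl carbon, so a [3,3] shift followed by ring closure gives the only ring (the oxolane, as its lactone).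
Forward order: dihydroferulic acid → propanoate of (S)-but-3-yn-2-ol → alkynylation of O-benzylvanillin → Z-alkene → Ireland–Claisen/lactonisation (ring formed) → lactone to cyclic ether → ozonolysis/reduction → stearoylation → debenzylation.
Stereochemistry: C-2 from a catalytic asymmetric alkynylation; C-3 and C-4 are relayed in one event from the purchased carbinol centre of (S)-but-3-yn-2-ol through a chair transition state, and that carbinol carbon is afterwards excised.

Key step: step 6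

Assumption: the Me2Zn/(S,S)-ProPhenol system is taken to deliver the alkynyl group to the Si face of aldehyde 6; if Mosher analysis of 7 shows the opposite sense, the (R,R)-ligand is used, and in either case the two carbinol epimers are separable diastereomers.

**Step 1**
Reactants: 1 3-(4-hydroxy-3-methoxyphenyl)propanoic acid (dihydroferulic acid)
Product: 3 3-[4-(benzyloxy)-3-methoxyphenyl]propanoic acid, via benzyl ester 2 (not isolated)
Conditions: BnBr (2.3 equiv), K2CO3, DMF, 60 °C; then NaOH, MeOH/H2O, 50 °C; HCl to pH 2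
Reagents that add atoms: benzyl bromide, BrCc1ccccc1; sodium hydroxide, [Na+].[OH-]
Why: Williamson O-benzylation of phenoxide and carboxylate followed by saponification of the benzyl ester should leave only the phenol protected; no stereocentre is involved.

**Step 2**
Reactants: 3 3-[4-(benzyloxy)-3-methoxyphenyl]propanoic acid; 4 (S)-but-3-yn-2-ol
Product: 5 (2S)-but-3-yn-2-yl 3-[4-(benzyloxy)-3-methoxyphenyl]propanoate
Conditions: EDC·HCl, DMAP (cat.), CH2Cl2, 0 °C → rt
Reagents that add atoms: none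
Why: Steglich-type carbodiimide esterification acylates the secondary propargylic alcohol at oxygen, so the purchased (S) centre is carried over unchanged.

**Step 3**
Reactants: 5 (2S)-but-3-yn-2-yl 3-[4-(benzyloxy)-3-methoxyphenyl]propanoate (1.5 equiv); 6 4-(benzyloxy)-3-methoxybenzaldehyde
Product: 7 (2S,5R)-5-[4-(benzyloxy)-3-methoxyphenyl]-5-hydroxypent-3-yn-2-yl 3-[4-(benzyloxy)-3-methoxyphenyl]propanoate
Conditions: Me2Zn, (S,S)-ProPhenol (20 mol%), Ph3PO (40 mol%), toluene, 0 °C → rt; aq NH4Cl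
Reagents that add atoms: none
Why: Catalytic asymmetric alkynylation of an aromatic aldehyde by an alkynylzinc held in a dinuclear zinc–ProPhenol complex should set the benzylic carbinol (5R, Si-face addition) under catalyst control, and dialkylzincs do not attack the ester.

**Step 4**
Reactants: 7 (2S,5R)-5-[4-(benzyloxy)-3-methoxyphenyl]-5-hydroxypent-3-yn-2-yl 3-[4-(benzyloxy)-3-methoxyphenyl]propanoate
Product: 8 (2S,5R)-5-[4-(benzyloxy)-3-methoxyphenyl]-5-[(triethylsilyl)oxy]pent-3-yn-2-yl 3-[4-(benzyloxy)-3-methoxyphenyl]propanoate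
Conditions: Et3SiCl, imidazole, CH2Cl2, 0 °C
Reagents that add atoms: chlorotriethylsilane, CC[Si](Cl)(CC)CC
Why: Silylation of the secondary alcohol masks the only acidic O–H before enolisation, and the triethylsilyl ether is chosen because the acid quench of step 6 removes it.

**Step 5**
Reactants: 8 (2S,5R)-5-[4-(benzyloxy)-3-methoxyphenyl]-5-[(triethylsilyl)oxy]pent-3-yn-2-yl 3-[4-(benzyloxy)-3-methoxyphenyl]propanoate
Product: 9 (2S,3Z,5S)-5-[4-(benzyloxy)-3-methoxyphenyl]-5-[(triethylsilyl)oxy]pent-3-en-2-yl 3-[4-(benzyloxy)-3-methoxyphenyl]propanoate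
Conditions: H2 (1 atm), Pd/CaCO3 poisoned with Pb(OAc)2, quinoline, EtOAc, rt
Reagents that add atoms: none
Why: Lindlar semihydrogenation adds H2 syn to give the Z-alkene while aryl benzyl ethers and the silyl ether survive; the carbinol descriptor changes from 5R to 5S only because the CIP ranking of alkynyl versus aryl changes.

**Step 6**
Reactants: 9 (2S,3Z,5S)-5-[4-(benzyloxy)-3-methoxyphenyl]-5-[(triethylsilyl)oxy]pent-3-en-2-yl 3-[4-(benzyloxy)-3-methoxyphenyl]propanoate
Product: 13 (3R,4S,5S)-3-[4-(benzyloxy)-3-methoxybenzyl]-5-[4-(benzyloxy)-3-methoxyphenyl]-4-[(1E)-prop-1-en-1-yl]oxolan-2-one, via silyl ketene acetal 10 (not isolated), via rearranged silyl ester 11 (not isolated), via hydroxy acid 12 (not isolated)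
Conditions: LiN(iPr)2 (1.3 equiv), Me3SiCl (3 equiv), THF, −78 °C → rt; then 1 M HCl, THF, rt
Reagents that add atoms: none
Why: LiN(iPr)2 in THF with Me3SiCl present deprotonates the propanoate kinetically to the E(O) enolate, trapped as ketene acetal 10 with the benzyl group cis to the allylic oxygen; on warming 10 undergoes a [3,3] shift that breaks the temporary allylic C–O bond and makes the C-3–C-4 bond, and the acid quench strips both silyl groups from 11 so that the freed benzylic hydroxyl O-1 of 12 attacks the carboxyl carbon C-5. The closest known reaction type is the Ireland–Claisen rearrangement followed by γ-lactonisation, the pairing also seen in Claisen/lactonisation of but-2-ene-1,4-diol derivatives. The ring closes by 5-exo-trig attack of O-1 on the acyl carbon, with retention at C-2 because that carbon is not the reacting centre. C-3 is set by suprafacial 1,3-chirality transfer from the (S)-carbinol carbon through a chair in which its methyl group is equatorial (the other chair would place that methyl 1,3-diaxial to the axial side chain of the Z-alkene); C-4 follows from the ketene acetal geometry, since Z-alkene plus E(O) acetal gives the syn acid and hence benzyl cis to propenyl in the lactone. The selectivities needed are E(O) over Z(O) enolisation and chair over boat, secured by kinetic enolisation without polar additive and by the Z-alkene with an equatorial methyl; the C-2 stereocentre is a spectator that can sit with its hydrogen over the ring and its aryl group anti to the forming bond.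

**Step 7**
Reactants: 13 (3R,4S,5S)-3-[4-(benzyloxy)-3-methoxybenzyl]-5-[4-(benzyloxy)-3-methoxyphenyl]-4-[(1E)-prop-1-en-1-yl]oxolan-2-one
Product: 14 (3R,4S,5S)-3-[4-(benzyloxy)-3-methoxybenzyl]-5-[4-(benzyloxy)-3-methoxyphenyl]-4-[(1E)-prop-1-en-1-yl]oxolan-2-ol (anomeric mixture)
Conditions: iBu2AlH (1.1 equiv), CH2Cl2, −78 °C; aq potassium sodium tartrate
Reagents that add atoms: none
Why: Partial reduction of a γ-lactone by iBu2AlH at low temperature stops at the lactol through a stable aluminium hemiacetal, and the non-basic conditions should leave the α-stereocentre untouched.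

**Step 8**
Reactants: 14 (3R,4S,5S)-3-[4-(benzyloxy)-3-methoxybenzyl]-5-[4-(benzyloxy)-3-methoxyphenyl]-4-[(1E)-prop-1-en-1-yl]oxolan-2-ol
Product: 15 (2S,3S,4R)-4-[4-(benzyloxy)-3-methoxybenzyl]-2-[4-(benzyloxy)-3-methoxyphenyl]-3-[(1E)-prop-1-en-1-yl]oxolane
Conditions: Et3SiH, BF3·OEt2, CH2Cl2, −78 → −40 °C
Reagents that add atoms: none
Why: Ionic hydrogenation of the lactol (oxocarbenium ion formation, then hydride transfer from the silane) gives the C-5 methylene without creating a stereocentre, and the low temperature is meant to keep the benzylic C-2–O-1 bond intact.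

**Step 9**
Reactants: 15 (2S,3S,4R)-4-[4-(benzyloxy)-3-methoxybenzyl]-2-[4-(benzyloxy)-3-methoxyphenyl]-3-[(1E)-prop-1-en-1-yl]oxolane
Product: 17 [(2S,3R,4R)-4-[4-(benzyloxy)-3-methoxybenzyl]-2-[4-(benzyloxy)-3-methoxyphenyl]oxolan-3-yl]methanol, via aldehyde 16 (not isolated)
Conditions: O3, CH2Cl2/MeOH, Sudan Red 7B, −78 °C; then NaBH4, −78 → 0 °C
Reagents that add atoms: ozone, [O-][O+]=O
Why: Ozonolysis of the only alkene with in situ borohydride reduction excises the former carbinol carbon and its methyl group and reduces the aldehyde before it can epimerise at C-3.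

**Step 10**
Reactants: 17 [(2S,3R,4R)-4-[4-(benzyloxy)-3-methoxybenzyl]-2-[4-(benzyloxy)-3-methoxyphenyl]oxolan-3-yl]methanol; 18 octadecanoyl chloride (stearoyl chloride)
Product: 19 [(2S,3R,4R)-4-[4-(benzyloxy)-3-methoxybenzyl]-2-[4-(benzyloxy)-3-methoxyphenyl]oxolan-3-yl]methyl octadecanoate
Conditions: pyridine, DMAP (cat.), CH2Cl2, 0 °C → rt
Reagents that add atoms: none
Why: DMAP-catalysed acylation of the only free (primary) hydroxyl by the acid chloride is a routine ester formation.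

**Step 11**
Reactants: 19 [(2S,3R,4R)-4-[4-(benzyloxy)-3-methoxybenzyl]-2-[4-(benzyloxy)-3-methoxyphenyl]oxolan-3-yl]methyl octadecanoate
Product: 20 [(2S,3R,4R)-4-(4-hydroxy-3-methoxybenzyl)-2-(4-hydroxy-3-methoxyphenyl)oxolan-3-yl]methyl octadecanoate (CNP0168412.1)
Conditions: H2 (1 atm), Pd/C, EtOAc, rt
Reagents that add atoms: none
Why: Hydrogenolysis of aryl benzyl ethers over Pd/C under neutral conditions should be faster than cleavage of the cyclic benzylic ether and leaves the ester untouched.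

**Compound list**
1 | 3-(4-hydroxy-3-methoxyphenyl)propanoic acid (dihydroferulic acid) | OC(=O)CCc1ccc(O)c(OC)c1 | starting material
2 | benzyl 3-[4-(benzyloxy)-3-methoxyphenyl]propanoate | O=C(CCc1ccc(OCc2ccccc2)c(OC)c1)OCc1ccccc1 | intermediate
3 | 3-[4-(benzyloxy)-3-methoxyphenyl]propanoic acid | OC(=O)CCc1ccc(OCc2ccccc2)c(OC)c1 | intermediate
4 | (S)-but-3-yn-2-ol | C[C@H](O)C#C | starting material
5 | (2S)-but-3-yn-2-yl 3-[4-(benzyloxy)-3-methoxyphenyl]propanoate | C[C@H](OC(=O)CCc1ccc(OCc2ccccc2)c(OC)c1)C#C | intermediate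
6 | 4-(benzyloxy)-3-methoxybenzaldehyde (O-benzylvanillin) | O=Cc1ccc(OCc2ccccc2)c(OC)c1 | starting material
7 | (2S,5R)-5-[4-(benzyloxy)-3-methoxyphenyl]-5-hydroxypent-3-yn-2-yl 3-[4-(benzyloxy)-3-methoxyphenyl]propanoate | C[C@H](OC(=O)CCc1ccc(OCc2ccccc2)c(OC)c1)C#C[C@H](O)c1ccc(OCc2ccccc2)c(OC)c1 | intermediate
8 | (2S,5R)-5-[4-(benzyloxy)-3-methoxyphenyl]-5-[(triethylsilyl)oxy]pent-3-yn-2-yl 3-[4-(benzyloxy)-3-methoxyphenyl]propanoate | C[C@H](OC(=O)CCc1ccc(OCc2ccccc2)c(OC)c1)C#C[C@H](O[Si](CC)(CC)CC)c1ccc(OCc2ccccc2)c(OC)c1 | intermediate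
9 | (2S,3Z,5S)-5-[4-(benzyloxy)-3-methoxyphenyl]-5-[(triethylsilyl)oxy]pent-3-en-2-yl 3-[4-(benzyloxy)-3-methoxyphenyl]propanoate | C[C@H](OC(=O)CCc1ccc(OCc2ccccc2)c(OC)c1)/C=C\[C@H](O[Si](CC)(CC)CC)c1ccc(OCc2ccccc2)c(OC)c1 | intermediate
10 | E-configured O-trimethylsilyl ketene acetal of 9 (benzylic CH2 cis to the allylic oxygen) | C[C@H](O/C(O[Si](C)(C)C)=C\Cc1ccc(OCc2ccccc2)c(OC)c1)/C=C\[C@H](O[Si](CC)(CC)CC)c1ccc(OCc2ccccc2)c(OC)c1 | intermediate
11 | trimethylsilyl (2R,3S,4E)-2-[4-(benzyloxy)-3-methoxybenzyl]-3-{(S)-[4-(benzyloxy)-3-methoxyphenyl][(triethylsilyl)oxy]methyl}hex-4-enoate | C/C=C/[C@H]([C@H](O[Si](CC)(CC)CC)c1ccc(OCc2ccccc2)c(OC)c1)[C@@H](Cc1ccc(OCc2ccccc2)c(OC)c1)C(=O)O[Si](C)(C)C | intermediate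
12 | (2R,3S,4E)-2-[4-(benzyloxy)-3-methoxybenzyl]-3-{(S)-[4-(benzyloxy)-3-methoxyphenyl](hydroxy)methyl}hex-4-enoic acid | C/C=C/[C@H]([C@H](O)c1ccc(OCc2ccccc2)c(OC)c1)[C@@H](Cc1ccc(OCc2ccccc2)c(OC)c1)C(=O)O | intermediate
13 | (3R,4S,5S)-3-[4-(benzyloxy)-3-methoxybenzyl]-5-[4-(benzyloxy)-3-methoxyphenyl]-4-[(1E)-prop-1-en-1-yl]oxolan-2-one | C/C=C/[C@H]1[C@@H](Cc2ccc(OCc3ccccc3)c(OC)c2)C(=O)O[C@@H]1c1ccc(OCc2ccccc2)c(OC)c1 | intermediate
14 | (3R,4S,5S)-3-[4-(benzyloxy)-3-methoxybenzyl]-5-[4-(benzyloxy)-3-methoxyphenyl]-4-[(1E)-prop-1-en-1-yl]oxolan-2-ol (anomeric mixture) | C/C=C/[C@H]1[C@@H](Cc2ccc(OCc3ccccc3)c(OC)c2)C(O)O[C@@H]1c1ccc(OCc2ccccc2)c(OC)c1 | intermediate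
15 | (2S,3S,4R)-4-[4-(benzyloxy)-3-methoxybenzyl]-2-[4-(benzyloxy)-3-methoxyphenyl]-3-[(1E)-prop-1-en-1-yl]oxolane | C/C=C/[C@H]1[C@@H](Cc2ccc(OCc3ccccc3)c(OC)c2)CO[C@@H]1c1ccc(OCc2ccccc2)c(OC)c1 | intermediate
16 | (2S,3S,4R)-4-[4-(benzyloxy)-3-methoxybenzyl]-2-[4-(benzyloxy)-3-methoxyphenyl]oxolane-3-carbaldehyde | O=C[C@H]1[C@@H](Cc2ccc(OCc3ccccc3)c(OC)c2)CO[C@@H]1c1ccc(OCc2ccccc2)c(OC)c1 | intermediate
17 | [(2S,3R,4R)-4-[4-(benzyloxy)-3-methoxybenzyl]-2-[4-(benzyloxy)-3-methoxyphenyl]oxolan-3-yl]methanol | OC[C@H]1[C@@H](Cc2ccc(OCc3ccccc3)c(OC)c2)CO[C@@H]1c1ccc(OCc2ccccc2)c(OC)c1 | intermediate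
18 | octadecanoyl chloride (stearoyl chloride) | CCCCCCCCCCCCCCCCCC(=O)Cl | starting material
19 | [(2S,3R,4R)-4-[4-(benzyloxy)-3-methoxybenzyl]-2-[4-(benzyloxy)-3-methoxyphenyl]oxolan-3-yl]methyl octadecanoate | CCCCCCCCCCCCCCCCCC(=O)OC[C@H]1[C@@H](Cc2ccc(OCc3ccccc3)c(OC)c2)CO[C@@H]1c1ccc(OCc2ccccc2)c(OC)c1 | intermediate
20 | [(2S,3R,4R)-4-(4-hydroxy-3-methoxybenzyl)-2-(4-hydroxy-3-methoxyphenyl)oxolan-3-yl]methyl octadecanoate | CCCCCCCCCCCCCCCCCC(=O)OC[C@H]1[C@@H](Cc2ccc(O)c(OC)c2)CO[C@@H]1c1ccc(O)c(OC)c1 | target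

**Totals**
Total step count: 11. Longest linear sequence: 11 steps (1 → 3 → 5 → 7 → 8 → 9 → 13 → 14 → 15 → 17 → 19 → 20).

**Three steps most likely to fail**

Step 6. The ketene acetal geometry may erode, or a boat transition state may compete because of the axial side chain of the Z-alkene. Either would place the benzyl group trans to the propenyl group at the α-carbon, while the chirality transfer to C-3 is unaffected. The fallback sets out from 9: the Claisen/lactonisation is run as before, and the resulting (3S,4S,5S)-3-[4-(benzyloxy)-3-methoxybenzyl]-5-[4-(benzyloxy)-3-methoxyphenyl]-4-[(1E)-prop-1-en-1-yl]oxolan-2-one F2 is deprotonated with LiN(SiMe3)2 in THF at −78 °C. The lactone enolate is then protonated with 2,6-di-tert-butylphenol from the face opposite the propenyl group, which should give the cis lactone under kinetic control and rejoin the route at 13.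

Step 3. The alkynylzinc may add slowly to the electron-rich aldehyde or with poor facial selectivity. The fallback sets out from 5: acyl Sonogashira coupling with 4-(benzyloxy)-3-methoxybenzoyl chloride (PdCl2(PPh3)2, CuI, Et3N, THF) should give the ynone (2S)-5-[4-(benzyloxy)-3-methoxyphenyl]-5-oxopent-3-yn-2-yl 3-[4-(benzyloxy)-3-methoxyphenyl]propanoate F1. Corey–Bakshi–Shibata reduction of F1 (methyl oxazaborolidine, catecholborane, toluene, −78 °C, catalyst enantiomer chosen for the 5R carbinol) then rejoins the route at 7. The 5S epimer is a separable diastereomer and can be returned to F1 with MnO2.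

Step 8. The Lewis acid may ionise the benzylic C-2–O-1 bond, leading to ring opening with over-reduction or to epimerisation at C-2. The fallback sets out from 13 and uses no Lewis acid. LiAlH4 (THF, 0 °C) should give the diol (2R,3S,4E)-2-[4-(benzyloxy)-3-methoxybenzyl]-3-{(S)-[4-(benzyloxy)-3-methoxyphenyl](hydroxy)methyl}hex-4-en-1-ol F3. Selective sulfonylation of the primary hydroxyl (TsCl, pyridine, 0 °C) gives the monotosylate (2R,3S,4E)-2-[4-(benzyloxy)-3-methoxybenzyl]-3-{(S)-[4-(benzyloxy)-3-methoxyphenyl](hydroxy)methyl}hex-4-en-1-yl 4-methylbenzenesulfonate F4. NaH (THF, 0 °C) then closes the ring by 5-exo-tet displacement by the benzylic alkoxide, touching no stereocentre, and rejoins the route at 15.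

**Further compounds**
F1 | step 3 | (2S)-5-[4-(benzyloxy)-3-methoxyphenyl]-5-oxopent-3-yn-2-yl 3-[4-(benzyloxy)-3-methoxyphenyl]propanoate | C[C@H](OC(=O)CCc1ccc(OCc2ccccc2)c(OC)c1)C#CC(=O)c1ccc(OCc2ccccc2)c(OC)c1
F2 | step 6 | (3S,4S,5S)-3-[4-(benzyloxy)-3-methoxybenzyl]-5-[4-(benzyloxy)-3-methoxyphenyl]-4-[(1E)-prop-1-en-1-yl]oxolan-2-one | C/C=C/[C@H]1[C@H](Cc2ccc(OCc3ccccc3)c(OC)c2)C(=O)O[C@@H]1c1ccc(OCc2ccccc2)c(OC)c1
F3 | step 8 | (2R,3S,4E)-2-[4-(benzyloxy)-3-methoxybenzyl]-3-{(S)-[4-(benzyloxy)-3-methoxyphenyl](hydroxy)methyl}hex-4-en-1-ol | C/C=C/[C@H]([C@H](O)c1ccc(OCc2ccccc2)c(OC)c1)[C@@H](Cc1ccc(OCc2ccccc2)c(OC)c1)CO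
F4 | step 8 | (2R,3S,4E)-2-[4-(benzyloxy)-3-methoxybenzyl]-3-{(S)-[4-(benzyloxy)-3-methoxyphenyl](hydroxy)methyl}hex-4-en-1-yl 4-methylbenzenesulfonate | C/C=C/[C@H]([C@H](O)c1ccc(OCc2ccccc2)c(OC)c1)[C@@H](Cc1ccc(OCc2ccccc2)c(OC)c1)COS(=O)(=O)c1ccc(C)cc1
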